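**Retrosynthetic overview**

1. Target ⇒ acetylation and E1cB dehydration of an aldol adduct (C7–C8 bond) made from (4S)-2-chloro-4-hydroxy-4-[(2Z)-oct-2-en-1-yl]cyclopent-2-en-1-one and methyl (5Z)-7-oxohept-5-enoate.
2. That hydroxy chloro enone ⇒ Stork–Danheiser 1,3-carbonyl transposition of a 2-chloro-3-ethoxy-5-hydroxy-5-alkenylcyclopent-2-enone; the (Z)-octenyl chain comes from a Z-Wittig on the aldehyde left by cleaving an (E)-but-2-enyl group; chlorine comes from NCS.
3. Key disconnection: the C12–C13 bond and the quaternary carbinol centre come from a Claisen [3,3] rearrangement of a cyclic enol allyl ether, generated by rhodium-carbenoid O–H insertion of 5-diazo-3-ethoxycyclopent-2-en-1-one into (2S)-but-3-en-2-ol (1,3-chirality transfer from the only bought stereocentre).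
4. Rings: the single carbocycle is bought as 3-ethoxycyclopent-2-en-1-one and carried through; no ring is made.
5. The enal ⇒ Z-Wittig of the ylide from methyl 5-bromopentanoate with glyoxal monoacetal, then acetal hydrolysis.

Assumption: positions are given in prostanoid numbering (C1 = ester carbon, ring = C8–C12), and (2S)-but-3-en-2-ol (≥98% ee, L-lactic acid series) is taken as a catalogue compound.

**Route**

Step 1
Reactants: 1 3-ethoxycyclopent-2-en-1-one
Product: 3 5-diazo-3-ethoxycyclopent-2-en-1-one, via trifluoroacetyl ketone 2 (not isolated)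
Conditions: LiN(SiMe3)2, THF, −78 °C; CF3CO2CH2CF3; aq. HCl; then MsN3, Et3N, H2O, MeCN, rt
Reagents that add atoms: methanesulfonyl azide, CS(=O)(=O)N=[N+]=[N-]; 2,2,2-trifluoroethyl trifluoroacetate, O=C(OCC(F)(F)F)C(F)(F)F (its acyl group is carried only by 2)
Why: Kinetic alpha-prime enolisation of the vinylogous ester and Claisen-type trifluoroacetylation activate C5 for a deacylative (Regitz-type) diazo transfer that gives the alpha-diazo ketone without creating a stereocentre.

Step 2
Reactants: 3 5-diazo-3-ethoxycyclopent-2-en-1-one; 4 (2S)-but-3-en-2-ol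
Product: 7 (5S)-5-[(2E)-but-2-en-1-yl]-3-ethoxy-5-hydroxycyclopent-2-en-1-one, via enol allyl ether 5 (not isolated), via hydroxy ketone 6 (not isolated)
Conditions: Rh2(OAc)4 (1 mol %), 4 (2 equiv), benzene, 80 °C, slow addition of 3; then DBU (0.1 equiv), rt
Reagents that add atoms: none
Why: Rhodium-carbenoid O–H insertion gives the ring-locked (Z)-enol allyl ether 5, which undergoes a Claisen [3,3]-sigmatropic rearrangement through a chair transition state with the carbinol methyl equatorial, so the C–O stereocentre of 4 is traded by 1,3-chirality transfer for the quaternary (S)-carbinol carbon (C12) and an E-alkene, after which base moves the enol-ether double bond of 6 into conjugation.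

Step 3
Reactants: 7 (5S)-5-[(2E)-but-2-en-1-yl]-3-ethoxy-5-hydroxycyclopent-2-en-1-one
Product: 8 (5S)-5-[(2E)-but-2-en-1-yl]-2-chloro-3-ethoxy-5-hydroxycyclopent-2-en-1-one
Conditions: NCS, CH2Cl2, 0 °C to rt
Reagents that add atoms: N-chlorosuccinimide, O=C1CCC(=O)N1Cl
Why: Electrophilic alpha-chlorination of the vinylogous ester at its nucleophilic C2 (the future C10) is much faster than attack on the isolated alkene and leaves the quaternary centre untouched.

Step 4
Reactants: 8 (5S)-5-[(2E)-but-2-en-1-yl]-2-chloro-3-ethoxy-5-hydroxycyclopent-2-en-1-one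
Product: 9 2-[(1R)-3-chloro-4-ethoxy-1-hydroxy-2-oxocyclopent-3-en-1-yl]acetaldehyde
Conditions: OsO4 (2 mol %), NaIO4, 2,6-lutidine, dioxane/H2O 3:1, rt
Reagents that add atoms: sodium periodate, [Na+].[O-][I](=O)(=O)=O
Why: Lemieux–Johnson oxidative cleavage takes the electron-rich disubstituted side-chain alkene in preference to the tetrasubstituted chloro-alkoxy enone, whose vinylogous-ester carbonyl is too poorly hydrated for alpha-ketol cleavage.

Step 5
Reactants: 9 2-[(1R)-3-chloro-4-ethoxy-1-hydroxy-2-oxocyclopent-3-en-1-yl]acetaldehyde; 10 hexyl(triphenyl)phosphonium bromide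
Product: 11 (5S)-2-chloro-3-ethoxy-5-hydroxy-5-[(2Z)-oct-2-en-1-yl]cyclopent-2-en-1-one
Conditions: NaN(SiMe3)2, THF, −78 °C (2.2 equiv ylide); then 9, −78 to 0 °C
Reagents that add atoms: none
Why: Salt-free Wittig olefination with the non-stabilised ylide gives the (Z)-alkene under kinetic control, and the excess ylide tolerates the free tertiary alcohol and the unreactive vinylogous-ester carbonyl.

Step 6
Reactants: 11 (5S)-2-chloro-3-ethoxy-5-hydroxy-5-[(2Z)-oct-2-en-1-yl]cyclopent-2-en-1-one
Product: 13 (4S)-2-chloro-4-hydroxy-4-[(2Z)-oct-2-en-1-yl]cyclopent-2-en-1-one, via allylic diol 12 (not isolated)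
Conditions: iBu2AlH (3 equiv), CH2Cl2, −78 °C; then 1 M HCl, THF, 0 °C to rt
Reagents that add atoms: water, O
Why: Stork–Danheiser 1,3-carbonyl transposition (1,2-reduction of the vinylogous ester, then acid hydrolysis of the enol ether with loss of the allylic hydroxyl) gives the 2-chloro-4-hydroxy enone while the quaternary centre stays outside the reacting array.

Step 7
Reactants: 14 methyl 5-bromopentanoate
Product: 15 (5-methoxy-5-oxopentyl)(triphenyl)phosphonium bromide
Conditions: PPh3, MeCN, 82 °C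
Reagents that add atoms: triphenylphosphine, c1ccc(cc1)P(c1ccccc1)c1ccccc1
Why: SN2 quaternisation of the phosphine by the primary bromide gives the Wittig salt.

Step 8
Reactants: 15 (5-methoxy-5-oxopentyl)(triphenyl)phosphonium bromide; 16 2,2-dimethoxyacetaldehyde
Product: 17 methyl (5Z)-7,7-dimethoxyhept-5-enoate
Conditions: NaN(SiMe3)2, THF, −78 °C; then anhydrous 16, −78 to 0 °C
Reagents that add atoms: none
Why: Z-selective Wittig olefination of the non-stabilised ester ylide with the glyoxal monoacetal under salt-free, low-temperature conditions sets the 5Z alkene.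

Step 9
Reactants: 17 methyl (5Z)-7,7-dimethoxyhept-5-enoate
Product: 18 methyl (5Z)-7-oxohept-5-enoate
Conditions: 10% aq. oxalic acid on SiO2, CH2Cl2, rt, short contact; used at once
Reagents that add atoms: water, O
Why: Mild heterogeneous acetal hydrolysis on wet acidic silica releases the (Z)-enal without the prolonged acid contact that would isomerise it to the E-enal.

Step 10
Reactants: 13 (4S)-2-chloro-4-hydroxy-4-[(2Z)-oct-2-en-1-yl]cyclopent-2-en-1-one; 18 methyl (5Z)-7-oxohept-5-enoate
Product: 19 methyl (5Z)-7-[(2S)-4-chloro-2-hydroxy-2-[(2Z)-oct-2-en-1-yl]-5-oxocyclopent-3-en-1-yl]-7-hydroxyhept-5-enoate (epimers at ring C1/C7)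
Conditions: LiN(iPr)2 (2.2 equiv), THF, −78 °C; then 18, −78 °C; AcOH
Reagents that add atoms: none
Why: Directed aldol addition of the alkoxide/alpha-prime lithium enolate dianion (kinetic deprotonation at C8) to the (Z)-enal in 1,2-fashion forms the C7–C8 bond, and the two new stereocentres arise as a mixture that is erased in the next step.

Step 11
Reactants: 19 methyl (5Z)-7-[(2S)-4-chloro-2-hydroxy-2-[(2Z)-oct-2-en-1-yl]-5-oxocyclopent-3-en-1-yl]-7-hydroxyhept-5-enoate
Product: 21 methyl (5Z,7E)-7-[(2R)-2-acetoxy-4-chloro-2-[(2Z)-oct-2-en-1-yl]-5-oxocyclopent-3-en-1-ylidene]hept-5-enoate, via diacetate 20 (not isolated)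
Conditions: Ac2O, Et3N, DMAP, CH2Cl2, 0 °C to rt
Reagents that add atoms: acetic anhydride, CC(=O)OC(C)=O
Why: DMAP-catalysed acetylation of both hydroxyls followed by E1cB elimination of the beta-acetoxy ketone gives the cross-conjugated dienone mainly as the 7E isomer (the minor 7Z isomer is removed by chromatography), while the tertiary acetate cannot eliminate because that would give an antiaromatic cyclopentadienone.

**Compound list**

1 | 3-ethoxycyclopent-2-en-1-one | CCOC1=CC(=O)CC1 | starting material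
2 | 3-ethoxy-5-(2,2,2-trifluoroacetyl)cyclopent-2-en-1-one | CCOC1=CC(=O)C(C(=O)C(F)(F)F)C1 | intermediate
3 | 5-diazo-3-ethoxycyclopent-2-en-1-one | CCOC1=CC(=O)C(=[N+]=[N-])C1 | intermediate
4 | (2S)-but-3-en-2-ol | C[C@H](O)C=C | starting material
5 | 1-{[(2S)-but-3-en-2-yl]oxy}-4-ethoxycyclopenta-1,3-dien-2-ol | CCOC1=CC(O)=C(O[C@@H](C)C=C)C1 | intermediate
6 | (2S)-2-[(2E)-but-2-en-1-yl]-4-ethoxy-2-hydroxycyclopent-3-en-1-one | C/C=C/C[C@@]1(O)C(=O)CC(OCC)=C1 | intermediate
7 | (5S)-5-[(2E)-but-2-en-1-yl]-3-ethoxy-5-hydroxycyclopent-2-en-1-one | C/C=C/C[C@@]1(O)C(=O)C=C(OCC)C1 | intermediate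
8 | (5S)-5-[(2E)-but-2-en-1-yl]-2-chloro-3-ethoxy-5-hydroxycyclopent-2-en-1-one | C/C=C/C[C@@]1(O)C(=O)C(Cl)=C(OCC)C1 | intermediate
9 | 2-[(1R)-3-chloro-4-ethoxy-1-hydroxy-2-oxocyclopent-3-en-1-yl]acetaldehyde | O=CC[C@@]1(O)C(=O)C(Cl)=C(OCC)C1 | intermediate
10 | hexyl(triphenyl)phosphonium bromide | CCCCCC[P+](c1ccccc1)(c1ccccc1)c1ccccc1.[Br-] | starting material
11 | (5S)-2-chloro-3-ethoxy-5-hydroxy-5-[(2Z)-oct-2-en-1-yl]cyclopent-2-en-1-one | CCCCC/C=C\C[C@@]1(O)C(=O)C(Cl)=C(OCC)C1 | intermediate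
12 | (1S)-3-chloro-4-ethoxy-1-[(2Z)-oct-2-en-1-yl]cyclopent-3-ene-1,2-diol (both C2 epimers) | CCCCC/C=C\C[C@@]1(O)C(O)C(Cl)=C(OCC)C1 | intermediate
13 | (4S)-2-chloro-4-hydroxy-4-[(2Z)-oct-2-en-1-yl]cyclopent-2-en-1-one | CCCCC/C=C\C[C@@]1(O)C=C(Cl)C(=O)C1 | intermediate
14 | methyl 5-bromopentanoate | COC(=O)CCCCBr | starting material
15 | (5-methoxy-5-oxopentyl)(triphenyl)phosphonium bromide | COC(=O)CCCC[P+](c1ccccc1)(c1ccccc1)c1ccccc1.[Br-] | intermediate
16 | 2,2-dimethoxyacetaldehyde | COC(OC)C=O | starting material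
17 | methyl (5Z)-7,7-dimethoxyhept-5-enoate | COC(=O)CCC/C=C\C(OC)OC | intermediate
18 | methyl (5Z)-7-oxohept-5-enoate | COC(=O)CCC/C=C\C=O | intermediate
19 | methyl (5Z)-7-[(2S)-4-chloro-2-hydroxy-2-[(2Z)-oct-2-en-1-yl]-5-oxocyclopent-3-en-1-yl]-7-hydroxyhept-5-enoate (epimers at ring C1/C7) | CCCCC/C=C\C[C@@]1(O)C=C(Cl)C(=O)C1C(O)/C=C\CCCC(=O)OC | intermediate
20 | methyl (5Z)-7-acetoxy-7-[(2S)-2-acetoxy-4-chloro-2-[(2Z)-oct-2-en-1-yl]-5-oxocyclopent-3-en-1-yl]hept-5-enoate (epimers at ring C1/C7) | CCCCC/C=C\C[C@@]1(OC(C)=O)C=C(Cl)C(=O)C1C(OC(C)=O)/C=C\CCCC(=O)OC | intermediate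
21 | methyl (5Z,7E)-7-[(2R)-2-acetoxy-4-chloro-2-[(2Z)-oct-2-en-1-yl]-5-oxocyclopent-3-en-1-ylidene]hept-5-enoate | CCCCC/C=C\C[C@@]1(OC(C)=O)C=C(Cl)C(=O)/C1=C/C=C\CCCC(=O)OC | target

The descriptor at the carbinol carbon changes from S (7, 8, 11–20) to R (21) only because the CIP ranking of its two ring neighbours swaps once C8 becomes an alkene carbon; the spatial arrangement is unchanged.

**Step count**

Total: 11 steps. Longest linear sequence: 8 steps (1 → 3 → 7 → 8 → 9 → 11 → 13 → 19 → 21); the enal 18 takes 3 steps.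

**Steps most likely to fail, with fallbacks**

Step 2 (carbenoid O–H insertion / Claisen) is the least precedented step for this ring system. The enol 5 may tautomerise to the plain O–H insertion product instead of rearranging, the carbenoid may suffer 1,2-hydride shift, and any boat transition state would erode the enantiomeric purity. The fallback sets out from 3 and returns at 7. Decompose 3 with BF3·OEt2 in the presence of 4 (CH2Cl2, −20 °C), a cationic O–H insertion that by-passes the enol, and isolate the ether 3-ethoxy-5-{[(2S)-but-3-en-2-yl]oxy}cyclopent-2-en-1-one F1 (both C5 epimers). Then form its potassium enolate (KH, 18-crown-6, THF, −20 °C), in which C5 is planar; it undergoes the anionic oxy-Claisen [3,3] shift at low temperature with the same chair chirality transfer and gives 7 after protonation and conjugation.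

Step 10 (dianion aldol) may fail in three ways: the lithium alkoxide of 13 can open by retro-aldol (racemising C12), the dianion may be poorly soluble, and the (Z)-enal 18 is base-sensitive. The fallback sets out from 13 and returns at 19. Silylate 13 (Me3SiCl, imidazole, DMF) to (4S)-2-chloro-4-[(2Z)-oct-2-en-1-yl]-4-[(trimethylsilyl)oxy]cyclopent-2-en-1-one F2. Form the mono-enolate (LiN(iPr)2, 1.1 equiv, THF, −78 °C) and add 18 to get methyl (5Z)-7-[(2S)-4-chloro-2-[(2Z)-oct-2-en-1-yl]-5-oxo-2-[(trimethylsilyl)oxy]cyclopent-3-en-1-yl]-7-hydroxyhept-5-enoate F3. Cleave the tertiary silyl ether with HF·pyridine (THF, 0 °C) to reach 19.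

Step 9 (acetal hydrolysis) may isomerise the (Z)-enal to the E-enal under acid. The fallback sets out from 15 and returns at 18. Olefinate the ylide of 15 (NaN(SiMe3)2, THF, −78 °C) with (tert-butyldimethylsilyloxy)acetaldehyde to give methyl (5Z)-7-[(tert-butyldimethylsilyl)oxy]hept-5-enoate F4. Desilylate (Bu4NF, THF, 0 °C) to methyl (5Z)-7-hydroxyhept-5-enoate F5, and oxidise under buffered, non-acidic conditions (Dess–Martin periodinane, NaHCO3, CH2Cl2, 0 °C) to 18.

**Further compounds**

F1 | step 2 | 3-ethoxy-5-{[(2S)-but-3-en-2-yl]oxy}cyclopent-2-en-1-one (both C5 epimers) | CCOC1=CC(=O)C(O[C@@H](C)C=C)C1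
F2 | step 10 | (4S)-2-chloro-4-[(2Z)-oct-2-en-1-yl]-4-[(trimethylsilyl)oxy]cyclopent-2-en-1-one | CCCCC/C=C\C[C@@]1(O[Si](C)(C)C)C=C(Cl)C(=O)C1
F3 | step 10 | methyl (5Z)-7-[(2S)-4-chloro-2-[(2Z)-oct-2-en-1-yl]-5-oxo-2-[(trimethylsilyl)oxy]cyclopent-3-en-1-yl]-7-hydroxyhept-5-enoate (epimers at ring C1/C7) | CCCCC/C=C\C[C@@]1(O[Si](C)(C)C)C=C(Cl)C(=O)C1C(O)/C=C\CCCC(=O)OC
F4 | step 9 | methyl (5Z)-7-[(tert-butyldimethylsilyl)oxy]hept-5-enoate | COC(=O)CCC/C=C\CO[Si](C)(C)C(C)(C)C
F5 | step 9 | methyl (5Z)-7-hydroxyhept-5-enoate | COC(=O)CCC/C=C\CO
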